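Everything rests on breaking the C1–C14 bond of the six-membered ring (C1, C10, C11–C14) while the ten-membered ring stays intact. C1 is the γ-carbon of the ring enoate C2=C3–CO2Me and becomes doubly allylic, so it is a latent nucleophile: its silyl dienolate is coupled, under palladium catalysis, with a tetrasubstituted alkenyl bromide (the future C14=C15 isopropylidene unit) held on a side chain at C10. One operation closes the cyclohexane, sets C1 trans to C10, places the isopropylidene group and returns the enoate to conjugation. The precursor is a monocyclic cyclodeca-1,5-diene hydroxy acid made from (R)-carvone, whose stereocentre becomes C10.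

Key step: step 14

Remark: 1,1-dibromo-2-methylprop-1-ene (4) is taken as a purchasable reagent; atom labels follow the target (ten-membered ring C1–C10; six-membered ring C1, C10, C11–C14; C15 isopropylidene carbon; C20 exocyclic methylene carbon).

Step 1
Reactants: 1 (R)-(−)-carvone
Product: 2 (5R)-5-(4-hydroxybut-1-en-2-yl)-2-methylcyclohex-2-en-1-one
Conditions: (CH2O)n, Me2AlCl (2.5 equiv), CH2Cl2, −20 °C to rt
Reagents that add atoms: formaldehyde (from paraformaldehyde), C=O
Why: Lewis-acid-promoted carbonyl-ene reaction of formaldehyde at the nucleophilic isopropenyl alkene (the enone alkene is deactivated) transfers a methyl hydrogen and gives the homoallylic alcohol whose new exocyclic methylene becomes C11=C20, leaving the stereocentre (future C10) untouched.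

Step 2
Reactants: 2 (5R)-5-(4-hydroxybut-1-en-2-yl)-2-methylcyclohex-2-en-1-one
Product: 3 (5R)-5-(4-iodobut-1-en-2-yl)-2-methylcyclohex-2-en-1-one
Conditions: I2, PPh3, imidazole, CH2Cl2, 0 °C
Reagents that add atoms: iodine, II
Why: Appel iodination converts the primary alcohol into the primary iodide by SN2 displacement of the oxyphosphonium group without touching the enone or the 1,1-disubstituted alkene.

Step 3
Reactants: 3 (5R)-5-(4-iodobut-1-en-2-yl)-2-methylcyclohex-2-en-1-one, 4 1,1-dibromo-2-methylprop-1-ene
Product: 6 (5R)-5-(5-bromo-6-methylhepta-1,5-dien-2-yl)-2-methylcyclohex-2-en-1-one, via alkylzinc iodide 5 (not isolated)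
Conditions: Zn dust, LiCl, THF, 40 °C; then 4 (1.5 equiv), PdCl2(DPEphos) (5 mol%), THF/DMF, rt
Reagents that add atoms: none
Why: Zinc insertion gives a ketone-tolerant alkylzinc iodide, and Negishi coupling at one of the two equivalent C–Br bonds of the gem-dibromoalkene should stop at the tetrasubstituted alkenyl bromide because the remaining, more hindered C–Br bond undergoes oxidative addition much more slowly.

Step 4
Reactants: 6 (5R)-5-(5-bromo-6-methylhepta-1,5-dien-2-yl)-2-methylcyclohex-2-en-1-one
Product: 7 (1R,4R,6R)-4-(5-bromo-6-methylhepta-1,5-dien-2-yl)-1-methyl-7-oxabicyclo[4.1.0]heptan-2-one (epoxide trans to the side chain)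
Conditions: 30% H2O2, NaOH (cat.), MeOH, 0 °C
Reagents that add atoms: hydrogen peroxide, OO
Why: Weitz–Scheffer nucleophilic epoxidation attacks only the electron-poor enone alkene, trans to the side chain, while the isolated alkenes and the alkenyl bromide are inert to hydroperoxide anion.

Step 5
Reactants: 7 (1R,4R,6R)-4-(5-bromo-6-methylhepta-1,5-dien-2-yl)-1-methyl-7-oxabicyclo[4.1.0]heptan-2-one
Product: 8 (3R)-3-(5-bromo-6-methylhepta-1,5-dien-2-yl)-5-oxopentanoic acid
Conditions: H5IO6 (3 equiv), THF/H2O, rt
Reagents that add atoms: water, O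
Why: Periodic acid hydrolyses the epoxide to the α,β-dihydroxy ketone and cleaves both the glycol and the resulting α-dicarbonyl unit (periodate cleavage), excising the methyl-bearing carbon as acetic acid and leaving an aldehyde (future C2) and an acid (future C8) on either side of the unchanged stereocentre.

Step 6
Reactants: 9 methyl (triphenylphosphoranylidene)acetate, 10 3-bromo-1,1-dimethoxypropane
Product: 12 methyl 5,5-dimethoxy-2-(triphenylphosphoranylidene)pentanoate, via phosphonium bromide 11 (not isolated)
Conditions: NaI (cat.), MeCN, reflux; then aq. NaOH, CH2Cl2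
Reagents that add atoms: none
Why: C-Alkylation of the stabilised ylide by the primary halide (iodide formed in situ by Finkelstein exchange) gives the phosphonium salt, which aqueous hydroxide deprotonates to the α-substituted stabilised ylide.

Step 7
Reactants: 8 (3R)-3-(5-bromo-6-methylhepta-1,5-dien-2-yl)-5-oxopentanoic acid, 12 methyl 5,5-dimethoxy-2-(triphenylphosphoranylidene)pentanoate
Product: 13 (3R,5E)-3-(5-bromo-6-methylhepta-1,5-dien-2-yl)-9,9-dimethoxy-6-(methoxycarbonyl)non-5-enoic acid
Conditions: 12 (2.2 equiv), toluene, 60 °C; aq. citric acid work-up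
Reagents that add atoms: none
Why: Wittig olefination with the α-substituted ester-stabilised ylide reacts only at the aldehyde (excess ylide absorbs the acid proton) and should place the aldehyde-derived chain trans to the ester (E), which is the C2=C3 geometry of the target.

Step 8
Reactants: 13 (3R,5E)-3-(5-bromo-6-methylhepta-1,5-dien-2-yl)-9,9-dimethoxy-6-(methoxycarbonyl)non-5-enoic acid
Product: 15 methyl (2E,5R)-9-bromo-2-(3,3-dimethoxypropyl)-5-(2-hydroxyethyl)-10-methyl-6-methylideneundeca-2,9-dienoate, via mixed carbonic anhydride 14 (not isolated)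
Conditions: i-BuOCOCl, N-methylmorpholine, THF, −15 °C; then NaBH4, H2O, 0 °C
Reagents that add atoms: none
Why: Activation of the acid as the mixed carbonic anhydride and reduction with NaBH4 gives the primary alcohol chemoselectively, since borohydride leaves the conjugated methyl ester, the acetal and the alkenyl bromide alone under these conditions.

Step 9
Reactants: 15 methyl (2E,5R)-9-bromo-2-(3,3-dimethoxypropyl)-5-(2-hydroxyethyl)-10-methyl-6-methylideneundeca-2,9-dienoate
Product: 16 methyl (2E,5R)-9-bromo-5-(2-hydroxyethyl)-10-methyl-6-methylidene-2-(3-oxopropyl)undeca-2,9-dienoate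
Conditions: AcOH/THF/H2O, 40 °C
Reagents that add atoms: water, O
Why: Mild acid hydrolysis of the dimethyl acetal liberates the aldehyde (future C6) without affecting the enoate, the primary alcohol or the alkenes.

Step 10
Reactants: 16 methyl (2E,5R)-9-bromo-5-(2-hydroxyethyl)-10-methyl-6-methylidene-2-(3-oxopropyl)undeca-2,9-dienoate, 17 tert-butyl (triphenylphosphoranylidene)acetate
Product: 19 methyl (2E,5R)-9-bromo-2-[(3Z)-5-tert-butoxy-4-iodo-5-oxopent-3-en-1-yl]-5-(2-hydroxyethyl)-10-methyl-6-methylideneundeca-2,9-dienoate, via iodo ylide 18 (not isolated)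
Conditions: 17, N-iodosuccinimide, CH2Cl2, −20 °C; then 16, 0 °C to rt
Reagents that add atoms: N-iodosuccinimide, O=C1CCC(=O)N1I
Why: Iodination of the stabilised ylide gives the α-iodo ylide in situ, whose Wittig reaction with the aldehyde should place the ester trans to the alkyl chain and hence iodine cis to C5 ((Z)-2-iodoenoate), the geometry needed for C6=C7.

Step 11
Reactants: 19 methyl (2E,5R)-9-bromo-2-[(3Z)-5-tert-butoxy-4-iodo-5-oxopent-3-en-1-yl]-5-(2-hydroxyethyl)-10-methyl-6-methylideneundeca-2,9-dienoate
Product: 20 methyl (2E,5R)-9-bromo-2-[(3Z)-5-tert-butoxy-4-iodo-5-oxopent-3-en-1-yl]-10-methyl-6-methylidene-5-(2-oxoethyl)undeca-2,9-dienoate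
Conditions: Dess–Martin periodinane, CH2Cl2, rt
Reagents that add atoms: none
Why: Dess–Martin oxidation converts the primary alcohol into the aldehyde (future C8) under neutral conditions that leave both enoates, the alkenyl halides and the β-stereocentre untouched.

Step 12
Reactants: 20 methyl (2E,5R)-9-bromo-2-[(3Z)-5-tert-butoxy-4-iodo-5-oxopent-3-en-1-yl]-10-methyl-6-methylidene-5-(2-oxoethyl)undeca-2,9-dienoate
Product: 21 1-tert-butyl 5-methyl (1E,5E,8R,10R)-8-(5-bromo-6-methylhepta-1,5-dien-2-yl)-10-hydroxycyclodeca-1,5-diene-1,5-dicarboxylate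
Conditions: CrCl2 (6 equiv), NiCl2 (2 mol%), Et3N, (S)-N-[2-(4-isopropyl-4,5-dihydrooxazol-2-yl)-6-methylphenyl]methanesulfonamide, THF, 0.003 M, rt
Reagents that add atoms: none
Why: Nozaki–Hiyama–Kishi reaction, in which zerovalent nickel inserts into the C–I bond of the 2-iodoenoate far faster than into the hindered alkenyl bromide and the resulting alkenylchromium adds to the aldehyde at high dilution to close the ten-membered ring with retention of alkene geometry; the chiral sulfonamide ligand on trivalent chromium controls the aldehyde face and sets C8 (R), the ligand enantiomer being chosen for that sense.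

Step 13
Reactants: 21 1-tert-butyl 5-methyl (1E,5E,8R,10R)-8-(5-bromo-6-methylhepta-1,5-dien-2-yl)-10-hydroxycyclodeca-1,5-diene-1,5-dicarboxylate
Product: 23 (1E,5E,8R,10R)-8-(5-bromo-6-methylhepta-1,5-dien-2-yl)-10-hydroxy-5-(methoxycarbonyl)cyclodeca-1,5-diene-1-carboxylic acid, via bis(trimethylsilyl) derivative 22 (not isolated)
Conditions: TMSOTf (3 equiv), 2,6-lutidine, CH2Cl2, 0 °C; then aq. citric acid, THF
Reagents that add atoms: none
Why: The silyl triflate cleaves the tert-butyl ester by O-silylation and loss of isobutene and silylates the alcohol, and mild aqueous acid then hydrolyses the labile trimethylsilyl ester and ether, so the acid is unmasked under buffered conditions that spare the acid-sensitive alkenes.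

Step 14
Reactants: 23 (1E,5E,8R,10R)-8-(5-bromo-6-methylhepta-1,5-dien-2-yl)-10-hydroxy-5-(methoxycarbonyl)cyclodeca-1,5-diene-1-carboxylic acid
Product: 26 microeunicellol A, via tris(trimethylsilyl) dienolate 24 (not isolated), via cyclised bis(trimethylsilyl) derivative 25 (not isolated)
Conditions: LiN(i-Pr)2 (3.3 equiv), THF/DMPU, −78 °C; TMSCl (4 equiv); solvent exchange; Pd(dba)2 (10 mol%), P(t-Bu)3 (20 mol%), ZnF2 (1 equiv), DMF, 80 °C; aq. citric acid work-up
Reagents that add atoms: none
Why: Proposed new method: the base forms the alkoxide, the carboxylate and, only at the methyl ester (a carboxylate is not γ-deprotonated), the dienolate, all three being silylated; zerovalent palladium then inserts into the C14–Br bond, fluoride-assisted transmetalation gives a palladium dienolate, and reductive elimination at the γ-carbon forms C1–C14 and restores the C2=C3 enoate, the closest known reactions being the palladium-catalysed γ-arylation of silyl dienolates of unsaturated esters and the intramolecular α-alkenylation of ketone enolates with alkenyl halides. The six-membered ring closes in a 6-exo mode on the dienolate C1=C2 bond, and γ-attack is secured by ring size because α-attack at C3 would need a bridged eight-membered ring. C1 is controlled by C10: in the ring-cis dienolate, allylic 1,3-strain keeps H10 in the alkene plane, so the side chain lies on the face opposite C9 and delivers C14 to that face, which should give the trans ring fusion (1S). The C2=C3 geometry is held by the ten-membered ring, and the base-free coupling stage avoids deprotonating the more acidic, doubly allylic product. Mild acid work-up removes the two remaining silyl groups and releases the target.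

Compound list
1 | (R)-(−)-carvone, (5R)-2-methyl-5-(prop-1-en-2-yl)cyclohex-2-en-1-one | CC(=C)[C@@H]1CC=C(C)C(=O)C1 | starting material
2 | (5R)-5-(4-hydroxybut-1-en-2-yl)-2-methylcyclohex-2-en-1-one | OCCC(=C)[C@@H]1CC=C(C)C(=O)C1 | intermediate
3 | (5R)-5-(4-iodobut-1-en-2-yl)-2-methylcyclohex-2-en-1-one | ICCC(=C)[C@@H]1CC=C(C)C(=O)C1 | intermediate
4 | 1,1-dibromo-2-methylprop-1-ene | CC(C)=C(Br)Br | starting material
5 | alkylzinc iodide derived from 3 | I[Zn]CCC(=C)[C@@H]1CC=C(C)C(=O)C1 | intermediate
6 | (5R)-5-(5-bromo-6-methylhepta-1,5-dien-2-yl)-2-methylcyclohex-2-en-1-one | CC(C)=C(Br)CCC(=C)[C@@H]1CC=C(C)C(=O)C1 | intermediate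
7 | (1R,4R,6R)-4-(5-bromo-6-methylhepta-1,5-dien-2-yl)-1-methyl-7-oxabicyclo[4.1.0]heptan-2-one | O=C1C[C@H](C(=C)CCC(Br)=C(C)C)C[C@H]2O[C@@]12C | intermediate
8 | (3R)-3-(5-bromo-6-methylhepta-1,5-dien-2-yl)-5-oxopentanoic acid | OC(=O)C[C@H](C(=C)CCC(Br)=C(C)C)CC=O | intermediate
9 | methyl (triphenylphosphoranylidene)acetate | COC(=O)C=P(c1ccccc1)(c1ccccc1)c1ccccc1 | starting material
10 | 3-bromo-1,1-dimethoxypropane | COC(OC)CCBr | starting material
11 | (5,5-dimethoxy-1-methoxy-1-oxopentan-2-yl)triphenylphosphonium bromide | COC(=O)C(CCC(OC)OC)[P+](c1ccccc1)(c1ccccc1)c1ccccc1.[Br-] | intermediate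
12 | methyl 5,5-dimethoxy-2-(triphenylphosphoranylidene)pentanoate | COC(=O)C(CCC(OC)OC)=P(c1ccccc1)(c1ccccc1)c1ccccc1 | intermediate
13 | (3R,5E)-3-(5-bromo-6-methylhepta-1,5-dien-2-yl)-9,9-dimethoxy-6-(methoxycarbonyl)non-5-enoic acid | OC(=O)C[C@H](C(=C)CCC(Br)=C(C)C)C/C=C(/C(=O)OC)CCC(OC)OC | intermediate
14 | mixed isobutyl carbonic anhydride of 13 | CC(C)COC(=O)OC(=O)C[C@H](C(=C)CCC(Br)=C(C)C)C/C=C(/C(=O)OC)CCC(OC)OC | intermediate
15 | methyl (2E,5R)-9-bromo-2-(3,3-dimethoxypropyl)-5-(2-hydroxyethyl)-10-methyl-6-methylideneundeca-2,9-dienoate | OCC[C@H](C(=C)CCC(Br)=C(C)C)C/C=C(/C(=O)OC)CCC(OC)OC | intermediate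
16 | methyl (2E,5R)-9-bromo-5-(2-hydroxyethyl)-10-methyl-6-methylidene-2-(3-oxopropyl)undeca-2,9-dienoate | OCC[C@H](C(=C)CCC(Br)=C(C)C)C/C=C(/C(=O)OC)CCC=O | intermediate
17 | tert-butyl (triphenylphosphoranylidene)acetate | CC(C)(C)OC(=O)C=P(c1ccccc1)(c1ccccc1)c1ccccc1 | starting material
18 | tert-butyl iodo(triphenylphosphoranylidene)acetate | CC(C)(C)OC(=O)C(I)=P(c1ccccc1)(c1ccccc1)c1ccccc1 | intermediate
19 | methyl (2E,5R)-9-bromo-2-[(3Z)-5-tert-butoxy-4-iodo-5-oxopent-3-en-1-yl]-5-(2-hydroxyethyl)-10-methyl-6-methylideneundeca-2,9-dienoate | OCC[C@H](C(=C)CCC(Br)=C(C)C)C/C=C(/C(=O)OC)CC/C=C(/C(=O)OC(C)(C)C)I | intermediate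
20 | methyl (2E,5R)-9-bromo-2-[(3Z)-5-tert-butoxy-4-iodo-5-oxopent-3-en-1-yl]-10-methyl-6-methylidene-5-(2-oxoethyl)undeca-2,9-dienoate | O=CC[C@H](C(=C)CCC(Br)=C(C)C)C/C=C(/C(=O)OC)CC/C=C(/C(=O)OC(C)(C)C)I | intermediate
21 | 1-tert-butyl 5-methyl (1E,5E,8R,10R)-8-(5-bromo-6-methylhepta-1,5-dien-2-yl)-10-hydroxycyclodeca-1,5-diene-1,5-dicarboxylate | CC(C)=C(Br)CCC(=C)[C@@H]1C/C=C(/C(=O)OC)CC/C=C(/C(=O)OC(C)(C)C)[C@H](O)C1 | intermediate
22 | trimethylsilyl ester and trimethylsilyl ether of 23 | CC(C)=C(Br)CCC(=C)[C@@H]1C/C=C(/C(=O)OC)CC/C=C(/C(=O)O[Si](C)(C)C)[C@H](O[Si](C)(C)C)C1 | intermediate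
23 | (1E,5E,8R,10R)-8-(5-bromo-6-methylhepta-1,5-dien-2-yl)-10-hydroxy-5-(methoxycarbonyl)cyclodeca-1,5-diene-1-carboxylic acid | CC(C)=C(Br)CCC(=C)[C@@H]1C/C=C(/C(=O)OC)CC/C=C(/C(=O)O)[C@H](O)C1 | intermediate
24 | tris(trimethylsilyl) derivative of 23: silyl ether, silyl ester and methyl trimethylsilyl ketene acetal (C1=C2 ring-cis dienolate) | CC(C)=C(Br)CCC(=C)[C@@H]1/C=C\C(=C(OC)O[Si](C)(C)C)CC/C=C(/C(=O)O[Si](C)(C)C)[C@H](O[Si](C)(C)C)C1 | intermediate
25 | bis(trimethylsilyl) derivative (silyl ether and silyl ester) of microeunicellol A | C=C1CCC(=C(C)C)[C@H]2/C=C(/C(=O)OC)CC/C=C(/C(=O)O[Si](C)(C)C)[C@H](O[Si](C)(C)C)C[C@H]12 | intermediate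
26 | microeunicellol A (1S,8R,10S; trans-fused 6/10 bicycle) | C=C1CCC(=C(C)C)[C@H]2/C=C(/C(=O)OC)CC/C=C(/C(=O)O)[C@H](O)C[C@H]12 | target

Total step count: 14. Longest linear sequence: 13 steps (steps 1–5 and 7–14; step 6 prepares the ylide).

Steps most likely to fail

1. Step 14 (proposed new method). What may go wrong: slow oxidative addition of zerovalent palladium into the hindered tetrasubstituted C–Br bond, so that the silyl dienolate is protodesilylated or couples through its α-carbon before the ring closes. The fallback uses known chemistry, sets out from 23 and returns to the route at 26. Compound 23 is treated with LiN(i-Pr)2 (3.2 equiv) in THF/DMPU at −78 °C and quenched cold with acetic acid; kinetic α-protonation of the ester dienolate should give the deconjugated β,γ-unsaturated ester F1 (C1=C2 ring-cis, hydrogen on C3). An intramolecular Heck reaction of the β,γ-unsaturated ester F1 (Pd(OAc)2, PPh3, Ag2CO3, MeCN, 70 °C) would then close the six-membered ring by 6-exo carbopalladation of C1=C2, and β-hydride elimination toward C3 would restore the conjugated ester and give 26 directly; the same allylic-strain argument governs C1.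

2. Step 12. What may go wrong: intermolecular coupling competing with ring closure, or poor facial selectivity of the aldehyde addition at C8. The fallback sets out from 20 and returns at 21. The ring is closed without chiral ligand (CrCl2, NiCl2 cat., DMSO, high dilution), accepting that the C8 epimer F2 forms beside 21. The mixture is oxidised with Dess–Martin periodinane to the ten-membered ring ketone F3, and Corey–Bakshi–Shibata reduction of the ring ketone F3 ((S)-2-methyl-CBS-oxazaborolidine, catecholborane, toluene, −78 °C) sets C8 by reagent control and gives 21.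

3. Step 1. What may go wrong: hydrogen transfer from the ring methine instead of the methyl group, which would erase the stereocentre, or Lewis-acid-induced degradation of the enone. The fallback sets out from 1 and returns at 2. Ene-type allylic chlorination of the isopropenyl group (Ca(OCl)2, CO2, CH2Cl2/H2O) gives the allylic chloride F4. A Barbier reaction of the allylic chloride F4 with indium powder and aqueous formaldehyde (THF/H2O) gives 2; the 2-substituted allyl unit is symmetrical, so either terminus leads to the same product.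

Further compounds
F1 | step 14 | deconjugated β,γ-unsaturated methyl ester isomer of 23 (C1=C2 ring-cis, C3 bearing H and CO2Me, C3 configuration not fixed) | CC(C)=C(Br)CCC(=C)[C@@H]1/C=C\C(C(=O)OC)CC/C=C(/C(=O)O)[C@H](O)C1
F2 | step 12 | C8 epimer of 21, 1-tert-butyl 5-methyl (1E,5E,8R,10S)-8-(5-bromo-6-methylhepta-1,5-dien-2-yl)-10-hydroxycyclodeca-1,5-diene-1,5-dicarboxylate | CC(C)=C(Br)CCC(=C)[C@@H]1C/C=C(/C(=O)OC)CC/C=C(/C(=O)OC(C)(C)C)[C@@H](O)C1
F3 | step 12 | 1-tert-butyl 5-methyl (1E,5E,8R)-8-(5-bromo-6-methylhepta-1,5-dien-2-yl)-10-oxocyclodeca-1,5-diene-1,5-dicarboxylate | CC(C)=C(Br)CCC(=C)[C@@H]1C/C=C(/C(=O)OC)CC/C=C(/C(=O)OC(C)(C)C)C(=O)C1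
F4 | step 1 | (5R)-5-(3-chloroprop-1-en-2-yl)-2-methylcyclohex-2-en-1-one | ClCC(=C)[C@@H]1CC=C(C)C(=O)C1
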